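**Retrosynthetic overview**
1. Feature: the central benzene (ring B) carries its six substituents in the order aryloxy, hydroxyl, bromine, aryloxy, hydroxyl, bromine. An inversion centre therefore maps C1–C3 onto C4–C6, and each half is a C3 chain with the oxidation pattern of an aryloxypyruvate (OCH2, C=O, CO2Et).
2. Endgame: 14 ⇒ 12 (last bromine of each outer ring set ortho to the free phenol) ⇒ 11 (O-demethylation) ⇒ quinone 10 ⇒ dihydroxyquinone 9 (the two ring B C–Br bonds come from vinylogous-acid C–OH groups).
3. Key disconnection: 9 ⇒ 2 × keto ester 6, cutting the two ring B bonds that join each aryloxy-bearing carbon to the former ester carbon of the other half (double Claisen).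
4. 6 ⇒ acrylate 4 (C=CH2 as a masked ketone) ⇒ phenol 2 + allylic bromide 3; 2 ⇐ 1.
5. Ring order: outer rings A and C are bought with 1 and already hold their para-related bromines. Ring B is the only ring formed, in step 4.

Key step: step 4

Remark: the target has no stereocentre and its diaryl ether axes are taken as freely rotating, so no stereochemical element has to be set.
Remark: two of the three bromines of each outer ring ride through the key step as spectators, because the position ortho to the ether oxygen cannot be addressed selectively by late bromination. Br2 also oxidizes a free hydroquinone, so the last bromination ends with a reductive quench.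

**Step 1**
Reactants: 1 1,4-dibromo-2,5-dimethoxybenzene
Product: 2 2,5-dibromo-4-methoxyphenol
Conditions: BBr3 (1.0 equiv), CH2Cl2, −78 °C → rt; H2O
Reagents that add atoms: none
Why: BBr3 cleavage of an aryl methyl ether (Lewis acid complexation, then SN2 attack of bromide on the methyl group); one equivalent of reagent can cleave on average only one of the two equivalent methoxy groups, and the monophenol is separated from unchanged 1 and from the diol by acid–base extraction.

**Step 2**
Reactants: 2 2,5-dibromo-4-methoxyphenol; 3 ethyl 2-(bromomethyl)acrylate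
Product: 4 ethyl 2-[(2,5-dibromo-4-methoxyphenoxy)methyl]acrylate
Conditions: K2CO3, acetone, rt → 50 °C
Reagents that add atoms: none
Why: Williamson ether synthesis on an allylic bromide, in which SN2 and SN2′ attack give the same product; the acrylate C=CH2 group is a base-stable mask of the ketone, so neither an enolizable, highly electrophilic bromopyruvate nor keto ester 6 is exposed to carbonate and phenoxide.

**Step 3**
Reactants: 4 ethyl 2-[(2,5-dibromo-4-methoxyphenoxy)methyl]acrylate
Product: 6 ethyl 3-(2,5-dibromo-4-methoxyphenoxy)-2-oxopropanoate, via secondary ozonide 5 (not isolated)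
Conditions: O3, CH2Cl2, −78 °C; then Me2S, −78 °C → rt
Reagents that add atoms: ozone, [O-][O+]=O
Why: Criegee ozonolysis with reductive work-up, the standard neutral way from a 2-substituted acrylate to an α-keto ester; the two bromines make the dialkoxyarene slow towards ozone, and the gas flow is stopped at the first persistent blue colour.

**Step 4**
Reactants: 6 ethyl 3-(2,5-dibromo-4-methoxyphenoxy)-2-oxopropanoate (two molecules)
Product: 9 2,5-dihydroxy-3,6-bis(2,5-dibromo-4-methoxyphenoxy)-1,4-benzoquinone, via acyclic trioxohexanoate 7 (not isolated), via disodium quinonediolate 8 (not isolated)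
Conditions: NaOEt (0.5 equiv at 0 °C, then 0.75 equiv), toluene–EtOH, reflux with distillation of EtOH, Ar; then 1 M HCl
Reagents that add atoms: none
Why: Proposed new method: half an equivalent of ethoxide converts part of 6 into the enolate at its OCH2 carbon (acidified by the ketone and by the electron-poor aryloxy group), and this carbon attacks the oxalyl-type ester carbonyl of a still neutral molecule of 6 and expels ethoxide, an intermolecular Claisen condensation that forms the first ring bond and gives 7, held as its 1,3-dicarbonyl enolate. The second charge of base deprotonates the remaining OCH2 group of 7, and that carbon closes ring B on the remaining ester by a 6-(enolendo)-exo-trig Dieckmann acylation, which forms the second ring bond. The cyclohexane-1,2,4,5-tetraone so formed is a tautomer of 9, so no oxidant is needed, and double deprotonation gives the sparingly soluble salt 8, from which acid sets 9 free. The closest known reaction type is the alkoxide-mediated self-condensation of arylpyruvic esters to 3,6-diaryl-2,5-dihydroxy-1,4-benzoquinones, the laboratory counterpart of terphenylquinone biosynthesis; an oxygen substituent on the nucleophilic carbon is not part of that precedent. The selectivity needed is C-acylation at the ester over aldol addition to the ketone (with lactonization of the aldolate to an isotetronate) and over O-acylation: those paths are reversible in hot ethoxide, whereas each Claisen event is fixed by deprotonation of its product, by distillation of ethanol and by precipitation of 8. Head-to-tail assembly is inherent because each molecule has one enolizable carbon and one ester, the C–OAr carbons of 8 are the electron-rich central carbons of 1,3-dioxygenated anions and so resist exchange with ethoxide, and no stereocentre remains in 9.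

**Step 5**
Reactants: 9 2,5-dihydroxy-3,6-bis(2,5-dibromo-4-methoxyphenoxy)-1,4-benzoquinone
Product: 10 2,5-dibromo-3,6-bis(2,5-dibromo-4-methoxyphenoxy)-1,4-benzoquinone
Conditions: (COBr)2 (3 equiv), DMF (0.2 equiv), CH2Cl2, 0 °C → rt
Reagents that add atoms: oxalyl bromide, O=C(Br)C(=O)Br
Why: Vilsmeier-type deoxybromination: each ring hydroxyl is a vinylogous carboxylic acid, is O-activated by the bromoiminium salt made from DMF and oxalyl bromide and is replaced by bromide through addition–elimination, as in the known conversions of cyclic 1,3-diketones into β-bromoenones and of hydroxyquinones into haloquinones; the degenerate tautomers of 9 lead to the same para-dibromide.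

**Step 6**
Reactants: 10 2,5-dibromo-3,6-bis(2,5-dibromo-4-methoxyphenoxy)-1,4-benzoquinone
Product: 11 2,5-dibromo-3,6-bis(2,5-dibromo-4-methoxyphenoxy)benzene-1,4-diol
Conditions: Na2S2O4, THF–H2O, rt
Reagents that add atoms: none
Why: Dithionite reduction of a quinone: the electron-poor dihaloquinone takes up two electrons and two protons rapidly while aryl bromides and ethers are inert, and the step is placed before demethylation because it turns the vinylogous-ester C–OAr bonds of 10 into robust diaryl ethers.

**Step 7**
Reactants: 11 2,5-dibromo-3,6-bis(2,5-dibromo-4-methoxyphenoxy)benzene-1,4-diol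
Product: 12 2,5-dibromo-3,6-bis(2,5-dibromo-4-hydroxyphenoxy)benzene-1,4-diol
Conditions: BBr3 (6 equiv), CH2Cl2, −78 °C → rt, Ar; H2O
Reagents that add atoms: none
Why: BBr3 demethylation of aryl methyl ethers; diaryl ether and C–Br bonds are inert to the reagent, and the free hydroxyls only bind boron until the aqueous quench, hence the excess.

**Step 8**
Reactants: 12 2,5-dibromo-3,6-bis(2,5-dibromo-4-hydroxyphenoxy)benzene-1,4-diol
Product: 14 2,5-dibromo-3,6-bis(2,3,5-tribromo-4-hydroxyphenoxy)benzene-1,4-diol (target), via octabromoquinone 13 (not isolated)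
Conditions: Br2 (3.1 equiv), AcOH–CH2Cl2, 0 °C → rt; then aq. Na2S2O4
Reagents that add atoms: bromine, BrBr
Why: Electrophilic aromatic bromination directed by the free phenol: each outer ring has one open ortho position (para is blocked by the ether oxygen, and the other CH is meta to the hydroxyl and flanked by bromine and the bulky aryloxy group), Br2 also oxidizes the central hydroquinone to 13, for which the third equivalent is supplied, and the dithionite quench returns ring B to the hydroquinone.

**Compound list**
1 | 1,4-dibromo-2,5-dimethoxybenzene | COc1cc(Br)c(OC)cc1Br | starting material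
2 | 2,5-dibromo-4-methoxyphenol | COc1cc(Br)c(O)cc1Br | intermediate
3 | ethyl 2-(bromomethyl)acrylate | CCOC(=O)C(=C)CBr | starting material
4 | ethyl 2-[(2,5-dibromo-4-methoxyphenoxy)methyl]acrylate | CCOC(=O)C(=C)COc1cc(Br)c(OC)cc1Br | intermediate
5 | ethyl 3-[(2,5-dibromo-4-methoxyphenoxy)methyl]-1,2,4-trioxolane-3-carboxylate (secondary ozonide, racemic, not isolated) | CCOC(=O)C1(COc2cc(Br)c(OC)cc2Br)OCOO1 | intermediate
6 | ethyl 3-(2,5-dibromo-4-methoxyphenoxy)-2-oxopropanoate | CCOC(=O)C(=O)COc1cc(Br)c(OC)cc1Br | intermediate
7 | ethyl 3,6-bis(2,5-dibromo-4-methoxyphenoxy)-2,4,5-trioxohexanoate (drawn in the neutral keto form, present as sodium enolate, C3 labile, not isolated) | CCOC(=O)C(=O)C(Oc1cc(Br)c(OC)cc1Br)C(=O)C(=O)COc1cc(Br)c(OC)cc1Br | intermediate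
8 | disodium salt of 2,5-dihydroxy-3,6-bis(2,5-dibromo-4-methoxyphenoxy)-1,4-benzoquinone (not isolated) | [Na+].[Na+].[O-]C1=C(Oc2cc(Br)c(OC)cc2Br)C(=O)C([O-])=C(Oc2cc(Br)c(OC)cc2Br)C1=O | intermediate
9 | 2,5-dihydroxy-3,6-bis(2,5-dibromo-4-methoxyphenoxy)-1,4-benzoquinone | O=C1C(O)=C(Oc2cc(Br)c(OC)cc2Br)C(=O)C(O)=C1Oc1cc(Br)c(OC)cc1Br | intermediate
10 | 2,5-dibromo-3,6-bis(2,5-dibromo-4-methoxyphenoxy)-1,4-benzoquinone | O=C1C(Br)=C(Oc2cc(Br)c(OC)cc2Br)C(=O)C(Br)=C1Oc1cc(Br)c(OC)cc1Br | intermediate
11 | 2,5-dibromo-3,6-bis(2,5-dibromo-4-methoxyphenoxy)benzene-1,4-diol | Oc1c(Br)c(Oc2cc(Br)c(OC)cc2Br)c(O)c(Br)c1Oc1cc(Br)c(OC)cc1Br | intermediate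
12 | 2,5-dibromo-3,6-bis(2,5-dibromo-4-hydroxyphenoxy)benzene-1,4-diol | Oc1c(Br)c(Oc2cc(Br)c(O)cc2Br)c(O)c(Br)c1Oc1cc(Br)c(O)cc1Br | intermediate
13 | 2,5-dibromo-3,6-bis(2,3,5-tribromo-4-hydroxyphenoxy)-1,4-benzoquinone (not isolated) | O=C1C(Br)=C(Oc2cc(Br)c(O)c(Br)c2Br)C(=O)C(Br)=C1Oc1cc(Br)c(O)c(Br)c1Br | intermediate
14 | 2,5-dibromo-3,6-bis(2,3,5-tribromo-4-hydroxyphenoxy)benzene-1,4-diol (CNP0163357.0) | Oc1c(Br)cc(Oc2c(O)c(Br)c(Oc3cc(Br)c(O)c(Br)c3Br)c(O)c2Br)c(Br)c1Br | target

**Total step count:** 8
**Longest linear sequence:** 8 steps (1 → 14); two molecules of 6 enter step 4.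

**Steps most likely to fail**

Step 4. Aldol addition at the ketone followed by lactonization may outrun C-acylation, or the 1,2-dicarbonyl units may degrade in hot alkoxide before the ring closes. The fallback sets out from phenol 2 and uses known chemistry. Two equivalents of 2 with K2CO3 in MeCN at rt are combined with tetrabromo-1,4-benzoquinone F1 (bromanil, bought). Addition–elimination at one C–Br bond gives 2,3,5-tribromo-6-(2,5-dibromo-4-methoxyphenoxy)-1,4-benzoquinone F2. Its aryloxy oxygen deactivates the carbonyl group it is conjugated with, so the second phenoxide enters at the para-related carbon. This is the established reaction of haloanils with phenoxides to 2,5-diaryloxy-3,6-dihaloquinones. The fallback comes back to the route at 10.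

Step 5. Bromide may displace the aryloxy groups at the vinylogous-ester carbons as HBr builds up, or activation may stay incomplete because 9 dissolves poorly. The fallback sets out from 9 and separates activation from halide delivery. Tf2O and pyridine in CH2Cl2 (−78 → 0 °C) give 3,6-bis(2,5-dibromo-4-methoxyphenoxy)-2,5-bis(trifluoromethylsulfonyloxy)-1,4-benzoquinone F3. LiBr in THF at 0 °C then replaces the triflate groups by addition–elimination under acid-free conditions. The fallback comes back at 10.

Step 8. Bromine may attack ipso, para to the phenol hydroxyl, with oxidative cleavage of the diaryl ether, or bromination may go on at the last CH. The fallback sets out from 10 and moves the bromination ahead of both the reduction and the deprotection, so that no free phenol or hydroquinone meets an electrophilic bromine source. N-Bromosuccinimide (2.2 equiv) in CF3CO2H with catalytic H2SO4 brominates each outer ring ortho to the methoxy group, the stronger donor beside the weakly donating quinonyl oxygen. This gives 2,5-dibromo-3,6-bis(2,3,5-tribromo-4-methoxyphenoxy)-1,4-benzoquinone F4. Na2S2O4 in THF–H2O reduces it to 2,5-dibromo-3,6-bis(2,3,5-tribromo-4-methoxyphenoxy)benzene-1,4-diol F5. BBr3 in CH2Cl2 then cleaves the two flanked methoxy groups, and the fallback comes back at 14.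

**Further compounds**
F1 | step 4 | tetrabromo-1,4-benzoquinone (bromanil, bought) | O=C1C(Br)=C(Br)C(=O)C(Br)=C1Br
F2 | step 4 | 2,3,5-tribromo-6-(2,5-dibromo-4-methoxyphenoxy)-1,4-benzoquinone | O=C1C(Br)=C(Br)C(=O)C(Br)=C1Oc1cc(Br)c(OC)cc1Br
F3 | step 5 | 3,6-bis(2,5-dibromo-4-methoxyphenoxy)-2,5-bis(trifluoromethylsulfonyloxy)-1,4-benzoquinone | O=C1C(OS(=O)(=O)C(F)(F)F)=C(Oc2cc(Br)c(OC)cc2Br)C(=O)C(OS(=O)(=O)C(F)(F)F)=C1Oc1cc(Br)c(OC)cc1Br
F4 | step 8 | 2,5-dibromo-3,6-bis(2,3,5-tribromo-4-methoxyphenoxy)-1,4-benzoquinone | O=C1C(Br)=C(Oc2cc(Br)c(OC)c(Br)c2Br)C(=O)C(Br)=C1Oc1cc(Br)c(OC)c(Br)c1Br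
F5 | step 8 | 2,5-dibromo-3,6-bis(2,3,5-tribromo-4-methoxyphenoxy)benzene-1,4-diol | Oc1c(Br)c(Oc2cc(Br)c(OC)c(Br)c2Br)c(O)c(Br)c1Oc1cc(Br)c(OC)c(Br)c1Br
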